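## Retrosynthetic overview

1. The target comes from release of the C19 acid and C15 alcohol. The C12–C13 bond comes from a nickel-catalysed decarboxylative alkenylation of a C13 carboxylic acid with an (E)-alkenylzinc.
2. The 7α-OH/8(17)-ene unit comes from a singlet-oxygen ene reaction of a 6β-benzoyloxy-7-ene; the 6β-oxygen comes from α-face hydride reduction of a 7-en-6-one.
3. Ring B (formed second) comes from aldol condensation of a 1,5-diketone. That diketone is made by a photochemical de Mayo [2+2]/retro-aldol between a ring A cyclohexene and a 3-alkylpentane-2,4-dione (C5–C6 and C9–C10 bonds, C10 quaternary centre).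
4. Ring A (formed first) comes from ring-closing metathesis. Its C4 quaternary centre comes from Fráter–Seebach double alkylation of tert-butyl (R)-3-hydroxybutanoate, the only source of chirality.

Assumption: 5-iodo-2-methylpent-1-ene and methyl 4-acetyl-5-oxohexanoate are bought as catalogue chemicals; bicyclic compounds carry labdane numbering (C1–C10 decalin, C11–C16 side chain, C17 on C8, C18/C19 on C4, C20 on C10; α = face opposite C20; "9βH" = side chain α).

## Route

Step 1
Reactants: 1 tert-butyl (R)-3-hydroxybutanoate; 2 5-iodo-2-methylpent-1-ene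
Product: 3 tert-butyl (2R,3R)-3-hydroxy-2-(4-methylpent-4-en-1-yl)butanoate
Conditions: LiN(iPr)2 (2.2 equiv), THF, −78 → −20 °C; then 2, DMPU, −20 °C → rt
Reagents that add atoms: none
Why: Fráter–Seebach alkylation; the lithium-chelated alkoxide–enolate dianion is attacked on the face away from the C3 methyl group, giving the anti (2R,3R) product.

Step 2
Reactants: 3 tert-butyl (2R,3R)-3-hydroxy-2-(4-methylpent-4-en-1-yl)butanoate
Product: 4 tert-butyl (2S,3R)-3-hydroxy-2-methyl-2-(4-methylpent-4-en-1-yl)butanoate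
Conditions: LiN(iPr)2 (2.5 equiv), THF/DMPU, −78 → −20 °C; then MeI, −78 → 0 °C
Reagents that add atoms: iodomethane, CI
Why: Second Fráter–Seebach alkylation; methyl iodide enters from the same enolate face as in step 1, so the order chain-then-methyl fixes the quaternary carbon (future C4) as 2S under control of the bought C3 carbinol.

Step 3
Reactants: 4 tert-butyl (2S,3R)-3-hydroxy-2-methyl-2-(4-methylpent-4-en-1-yl)butanoate
Product: 5 tert-butyl (2S)-2-methyl-2-(4-methylpent-4-en-1-yl)but-3-enoate
Conditions: Burgess reagent, toluene, 80 °C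
Reagents that add atoms: none
Why: Burgess syn-dehydration; the only β-hydrogens are on the methyl group (the other neighbour is quaternary), so the vinyl group forms regiospecifically and the used-up carbinol centre disappears.

Step 4
Reactants: 5 tert-butyl (2S)-2-methyl-2-(4-methylpent-4-en-1-yl)but-3-enoate
Product: 6 tert-butyl (1S)-1,3-dimethylcyclohex-2-ene-1-carboxylate
Conditions: second-generation Grubbs catalyst (3 mol %), CH2Cl2, 40 °C
Reagents that add atoms: none
Why: Ring-closing metathesis of the vinyl and isopropenyl termini closes ring A as the C5=C10 trisubstituted cyclohexene with loss of ethene; the quaternary centre is untouched.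

Step 5
Reactants: 6 tert-butyl (1S)-1,3-dimethylcyclohex-2-ene-1-carboxylate; 7 methyl 4-acetyl-5-oxohexanoate
Product: 9 tert-butyl (1S,3R)-2-acetyl-3-(1-methoxy-1,5-dioxohexan-4-yl)-1,3-dimethylcyclohexane-1-carboxylate (mixed epimers at C2/chain methine), via cyclobutanol photoadduct 8 (not isolated)
Conditions: 7 (4 equiv), hν (300 nm), MeCN, N2, 20 °C; then SiO2 to complete the retro-aldol
Reagents that add atoms: none
Why: Proposed new method: a de Mayo reaction (enol [2+2] photocycloaddition, then retro-aldol) not yet shown for a 3-alkylated pentane-2,4-dione adding to a trisubstituted cyclohexene beside a quaternary carbon; the hydrogen-bonded enol of 7 is the only strong absorber at 300 nm, its excited state bonds first from the hydroxy-bearing carbon (C6) to the less substituted alkene carbon C5 to give the tertiary C10/acyl-stabilised C9 1,4-biradical, closure then makes the C9–C10 bond and the quaternary C10, and cyclobutanol 8 opens to 9; both bonds form cis on the face anti to the pseudoaxial tert-butyl ester, placing the C10 methyl cis to the ester (estimated about 5:1, the weakest stereocontrol in the route), while C5 and C9 are left for equilibration in step 6; the closest known chemistry is the de Mayo reaction of acetylacetone with cyclohexene or isobutene.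

Step 6
Reactants: 9 tert-butyl (1S,3R)-2-acetyl-3-(1-methoxy-1,5-dioxohexan-4-yl)-1,3-dimethylcyclohexane-1-carboxylate
Product: 10 19-tert-butyl hydrogen 6-oxo-14,15,16-trinor-9βH-labd-7-ene-13,19-dioate
Conditions: KOH, MeOH/H2O, 65 °C; then aq HCl to pH 3
Reagents that add atoms: none
Why: Intramolecular aldol condensation with concurrent saponification of the unhindered methyl ester; the C7 enolate attacks the less hindered C8 carbonyl to close ring B, C5 equilibrates to the trans ring fusion, and C9 equilibrates through the dienolate to the pseudoaxial α side chain that avoids A(1,2) strain with the C8 methyl (as in the base epimerisation of polygodial to its 9-epimer).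

Step 7
Reactants: 10 19-tert-butyl hydrogen 6-oxo-14,15,16-trinor-9βH-labd-7-ene-13,19-dioate
Product: 11 19-tert-butyl hydrogen 6β-hydroxy-14,15,16-trinor-9βH-labd-7-ene-13,19-dioate
Conditions: NaBH4, CeCl3·7H2O, MeOH, −40 °C
Reagents that add atoms: none
Why: Luche 1,2-reduction; the β face of C6 is screened by the axial C20 methyl and the axial C19 ester, so hydride adds from the α face and gives the axial 6β-alcohol.

Step 8
Reactants: 11 19-tert-butyl hydrogen 6β-hydroxy-14,15,16-trinor-9βH-labd-7-ene-13,19-dioate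
Product: 12 19-tert-butyl hydrogen 6β-benzoyloxy-14,15,16-trinor-9βH-labd-7-ene-13,19-dioate
Conditions: BzOTf (3 equiv), pyridine, CH2Cl2, −78 → 0 °C; aq NaHCO3 work-up (returns the side-chain acid from its mixed anhydride)
Reagents that add atoms: benzoyl trifluoromethanesulfonate, O=C(OS(=O)(=O)C(F)(F)F)c1ccccc1
Why: O-acylation with benzoyl triflate, chosen for the hindered axial alcohol; the bulky tert-butyl ester keeps the 6β-oxygen from closing the 19,6-lactone.

Step 9
Reactants: 12 19-tert-butyl hydrogen 6β-benzoyloxy-14,15,16-trinor-9βH-labd-7-ene-13,19-dioate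
Product: 14 19-tert-butyl hydrogen 6β-benzoyloxy-7α-hydroxy-14,15,16-trinor-9βH-labd-8(17)-ene-13,19-dioate, via 7α-hydroperoxide 13 (not isolated)
Conditions: O2, tetraphenylporphyrin (cat.), hν (visible), CH2Cl2, 0 °C; then PPh3
Reagents that add atoms: dioxygen, O=O
Why: Schenck ene reaction; singlet oxygen attacks C7 from the α face (β face blocked by the 6β-benzoate and C20), and only the C17 methyl hydrogens are available there (H9 is β, H6α is pseudoequatorial and geminal to the ester), so the 7α-hydroperoxide with the 8(17)-methylene forms and PPh3 reduces it to the 7α-alcohol.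

Step 10
Reactants: 15 but-2-yn-1-ol
Product: 16 tert-butyl(but-2-yn-1-yloxy)dimethylsilane
Conditions: TBSCl, imidazole, DMF, rt
Reagents that add atoms: tert-butyldimethylsilyl chloride, CC(C)(C)[Si](C)(C)Cl
Why: Standard silyl ether formation to protect the future C15 hydroxyl.

Step 11
Reactants: 14 19-tert-butyl hydrogen 6β-benzoyloxy-7α-hydroxy-14,15,16-trinor-9βH-labd-8(17)-ene-13,19-dioate; 16 tert-butyl(but-2-yn-1-yloxy)dimethylsilane
Product: 20 tert-butyl 6β-benzoyloxy-15-(tert-butyldimethylsilyloxy)-7α-hydroxy-9βH-labda-8(17),13E-dien-19-oate, via tetrachlorophthalimidyl ester 17 (not isolated), via alkenylzirconocene chloride 18 (not isolated), via alkenylzinc chloride 19 (not isolated)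
Conditions: 14, N-hydroxytetrachlorophthalimide, N,N′-diisopropylcarbodiimide, CH2Cl2, rt; separately 16, Cp2Zr(H)Cl, THF, rt, then ZnCl2; combine, Ni(acac)2 (10 mol %), 2,2′-bipyridine (10 mol %), THF/DMF, rt
Reagents that add atoms: none
Why: Nickel-catalysed decarboxylative alkenylation of a redox-active ester with an alkenylzinc; syn-hydrozirconation puts the metal on the methyl-bearing alkyne carbon trans to the CH2O group, so the 13E geometry is fixed before coupling and no stereocentre is touched.

Step 12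
Reactants: 20 tert-butyl 6β-benzoyloxy-15-(tert-butyldimethylsilyloxy)-7α-hydroxy-9βH-labda-8(17),13E-dien-19-oate
Product: 22 CNP0149011.1 (6β-benzoyloxy-7α,15-dihydroxy-9βH-labda-8(17),13E-dien-19-oic acid), via bis(trimethylsilyl) intermediate 21 (not isolated)
Conditions: TMSOTf, 2,6-lutidine, CH2Cl2, 0 °C; then HF·pyridine, THF, 0 °C → rt
Reagents that add atoms: none
Why: Silyl-triflate cleavage of the tert-butyl ester (loss of isobutene under buffered, non-protic conditions that spare the benzoate and the allylic alcohols) followed by fluoride desilylation of the silyl ester and both silyl ethers.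

## Compound list

1 | tert-butyl (R)-3-hydroxybutanoate | C[C@@H](O)CC(=O)OC(C)(C)C | starting material
2 | 5-iodo-2-methylpent-1-ene | C=C(C)CCCI | starting material
3 | tert-butyl (2R,3R)-3-hydroxy-2-(4-methylpent-4-en-1-yl)butanoate | C[C@@H](O)[C@@H](CCCC(C)=C)C(=O)OC(C)(C)C | intermediate
4 | tert-butyl (2S,3R)-3-hydroxy-2-methyl-2-(4-methylpent-4-en-1-yl)butanoate | C[C@@H](O)[C@](C)(CCCC(C)=C)C(=O)OC(C)(C)C | intermediate
5 | tert-butyl (2S)-2-methyl-2-(4-methylpent-4-en-1-yl)but-3-enoate | C=C[C@](C)(CCCC(C)=C)C(=O)OC(C)(C)C | intermediate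
6 | tert-butyl (1S)-1,3-dimethylcyclohex-2-ene-1-carboxylate (ring A; C4 quaternary, C5=C10 olefin) | CC1=C[C@](C)(CCC1)C(=O)OC(C)(C)C | intermediate
7 | methyl 4-acetyl-5-oxohexanoate | COC(=O)CCC(C(C)=O)C(C)=O | starting material
8 | cyclobutanol photoadduct: tert-butyl 7-acetyl-8-hydroxy-7-(3-methoxy-3-oxopropyl)-2,6,8-trimethylbicyclo[4.2.0]octane-2-carboxylate, cis-fused, four-membered ring anti to the ester, C7/C8 unassigned | CC(=O)C2(CCC(=O)OC)[C@@]1(C)CCC[C@](C)(C(=O)OC(C)(C)C)[C@H]1C2(C)O | intermediate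
9 | tert-butyl (1S,3R)-2-acetyl-3-(1-methoxy-1,5-dioxohexan-4-yl)-1,3-dimethylcyclohexane-1-carboxylate (C10 methyl cis to the ester; epimers at C2 and the chain methine) | CC(=O)C(CCC(=O)OC)[C@@]1(C)CCC[C@](C)(C(=O)OC(C)(C)C)C1C(C)=O | intermediate
10 | 19-tert-butyl hydrogen 6-oxo-14,15,16-trinor-9βH-labd-7-ene-13,19-dioate (4β-ester, 5α-H, C9 chain α, 10β-Me) | CC=1[C@@H](CCC(=O)O)[C@@]2(C)CCC[C@](C)(C(=O)OC(C)(C)C)[C@@H]2C(=O)C=1 | intermediate
11 | 19-tert-butyl hydrogen 6β-hydroxy-14,15,16-trinor-9βH-labd-7-ene-13,19-dioate | CC=1[C@@H](CCC(=O)O)[C@@]2(C)CCC[C@](C)(C(=O)OC(C)(C)C)[C@@H]2[C@H](O)C=1 | intermediate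
12 | 19-tert-butyl hydrogen 6β-benzoyloxy-14,15,16-trinor-9βH-labd-7-ene-13,19-dioate | CC=1[C@@H](CCC(=O)O)[C@@]2(C)CCC[C@](C)(C(=O)OC(C)(C)C)[C@@H]2[C@H](OC(=O)c2ccccc2)C=1 | intermediate
13 | 19-tert-butyl hydrogen 6β-benzoyloxy-7α-hydroperoxy-14,15,16-trinor-9βH-labd-8(17)-ene-13,19-dioate | C=C1[C@@H](CCC(=O)O)[C@@]2(C)CCC[C@](C)(C(=O)OC(C)(C)C)[C@@H]2[C@H](OC(=O)c2ccccc2)[C@H]1OO | intermediate
14 | 19-tert-butyl hydrogen 6β-benzoyloxy-7α-hydroxy-14,15,16-trinor-9βH-labd-8(17)-ene-13,19-dioate | C=C1[C@@H](CCC(=O)O)[C@@]2(C)CCC[C@](C)(C(=O)OC(C)(C)C)[C@@H]2[C@H](OC(=O)c2ccccc2)[C@H]1O | intermediate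
15 | but-2-yn-1-ol | CC#CCO | starting material
16 | tert-butyl(but-2-yn-1-yloxy)dimethylsilane | CC#CCO[Si](C)(C)C(C)(C)C | intermediate
17 | 13-(4,5,6,7-tetrachloro-1,3-dioxoisoindolin-2-yl) 19-tert-butyl 6β-benzoyloxy-7α-hydroxy-14,15,16-trinor-9βH-labd-8(17)-ene-13,19-dioate | C=C1[C@@H](CCC(=O)ON3C(=O)c4c(Cl)c(Cl)c(Cl)c(Cl)c4C3=O)[C@@]2(C)CCC[C@](C)(C(=O)OC(C)(C)C)[C@@H]2[C@H](OC(=O)c2ccccc2)[C@H]1O | intermediate
18 | chlorobis(cyclopentadienyl)[(E)-4-(tert-butyldimethylsilyloxy)but-2-en-2-yl]zirconium | C/C(=C\CO[Si](C)(C)C(C)(C)C)[Zr](Cl)(C1C=CC=C1)C1C=CC=C1 | intermediate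
19 | [(E)-4-(tert-butyldimethylsilyloxy)but-2-en-2-yl]zinc chloride | C/C([Zn]Cl)=C\CO[Si](C)(C)C(C)(C)C | intermediate
20 | tert-butyl 6β-benzoyloxy-15-(tert-butyldimethylsilyloxy)-7α-hydroxy-9βH-labda-8(17),13E-dien-19-oate | C=C1[C@@H](CC/C(C)=C/CO[Si](C)(C)C(C)(C)C)[C@@]2(C)CCC[C@](C)(C(=O)OC(C)(C)C)[C@@H]2[C@H](OC(=O)c2ccccc2)[C@H]1O | intermediate
21 | trimethylsilyl 6β-benzoyloxy-15-(tert-butyldimethylsilyloxy)-7α-(trimethylsilyloxy)-9βH-labda-8(17),13E-dien-19-oate | C=C1[C@@H](CC/C(C)=C/CO[Si](C)(C)C(C)(C)C)[C@@]2(C)CCC[C@](C)(C(=O)O[Si](C)(C)C)[C@@H]2[C@H](OC(=O)c2ccccc2)[C@H]1O[Si](C)(C)C | intermediate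
22 | CNP0149011.1, 6β-benzoyloxy-7α,15-dihydroxy-9βH-labda-8(17),13E-dien-19-oic acid | C=C1[C@@H](CC/C(C)=C/CO)[C@@]2(C)CCC[C@](C)(C(=O)O)[C@@H]2[C@H](OC(=O)c2ccccc2)[C@H]1O | target

## Step count and risks

Total steps: 12. Longest linear sequence: 11 (steps 1–9, 11, 12).

Steps most likely to fail:

Step 5 (the new de Mayo variant). The 3-alkyl group lowers the enol content of 7 and crowds the carbon that must bond to C10, and the facial preference rests only on the C4 ester. Fallback with known chemistry, setting out from 6 and returning at 10: irradiate 6 with acetylacetone itself (the parent de Mayo reaction) to give tert-butyl (1S,3R)-2-acetyl-1,3-dimethyl-3-(2-oxopropyl)cyclohexane-1-carboxylate F1. Close ring B with KOH/MeOH to the C9-unsubstituted enone tert-butyl 6-oxo-11,12,13,14,15,16-hexanorlabd-7-en-19-oate F2. Convert it with TBSOTf/Et3N into the ring-conjugated silyl dienol ether tert-butyl 6-(tert-butyldimethylsilyloxy)-11,12,13,14,15,16-hexanorlabda-6,8-dien-19-oate F3. Add methyl acrylate at the γ-carbon C9 by a vinylogous Mukaiyama–Michael reaction (TBSOTf cat., CH2Cl2, −78 °C) to give 19-tert-butyl 13-methyl 6-oxo-14,15,16-trinor-9βH-labd-7-ene-13,19-dioate F4. Saponify and equilibrate with KOH in MeOH/H2O to reach 10.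

Step 9 (ene reaction). Face and site selectivity of singlet oxygen on the hindered olefin could erode. Fallback, setting out from 12 and returning at 14: epoxidise the 7-ene from the α face with mCPBA/NaHCO3 to 19-tert-butyl hydrogen 6β-benzoyloxy-7α,8α-epoxy-14,15,16-trinor-9βH-labdane-13,19-dioate F5. Isomerise it with Cp2TiCl (from Cp2TiCl2 and Mn dust, THF; trivalent titanium opens the epoxide to the tertiary C8 radical, which loses a C17 hydrogen) to the 7α-hydroxy-8(17)-ene 14. No side-chain olefin is present at this stage, so neither reagent has a competing site.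

Step 11 (late coupling). The free 7α-hydroxyl and the benzoate may interfere with activated-ester formation or consume the organozinc. Fallback, setting out from 14 and 16 and returning at 20: convert 16 by hydrozirconation (through 18) and iodine quench into (E)-tert-butyl[(3-iodobut-2-en-1-yl)oxy]dimethylsilane F6. Couple F6 directly with the free acid 14 by photoredox/nickel decarboxylative vinylation (Ir[dF(CF3)ppy]2(dtbbpy)PF6, NiCl2(dme), 4,4′-di-tert-butyl-2,2′-bipyridine, Cs2CO3, DMSO, blue LED). This oxidative route uses the carboxylate itself and an alkenyl iodide electrophile, with neither an activated ester nor an organozinc.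

Further compounds
F1 | step 5 | tert-butyl (1S,3R)-2-acetyl-1,3-dimethyl-3-(2-oxopropyl)cyclohexane-1-carboxylate | CC(=O)C[C@@]1(C)CCC[C@](C)(C(=O)OC(C)(C)C)C1C(C)=O
F2 | step 5 | tert-butyl 6-oxo-11,12,13,14,15,16-hexanorlabd-7-en-19-oate (5α-H, 10β-Me) | CC=1C[C@@]2(C)CCC[C@](C)(C(=O)OC(C)(C)C)[C@@H]2C(=O)C=1
F3 | step 5 | tert-butyl 6-(tert-butyldimethylsilyloxy)-11,12,13,14,15,16-hexanorlabda-6,8-dien-19-oate | CC1=C[C@@]2(C)CCC[C@](C)(C(=O)OC(C)(C)C)[C@@H]2C(O[Si](C)(C)C(C)(C)C)=C1
F4 | step 5 | 19-tert-butyl 13-methyl 6-oxo-14,15,16-trinor-9βH-labd-7-ene-13,19-dioate | CC=1[C@@H](CCC(=O)OC)[C@@]2(C)CCC[C@](C)(C(=O)OC(C)(C)C)[C@@H]2C(=O)C=1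
F5 | step 9 | 19-tert-butyl hydrogen 6β-benzoyloxy-7α,8α-epoxy-14,15,16-trinor-9βH-labdane-13,19-dioate | C[C@]13[C@@H](CCC(=O)O)[C@@]2(C)CCC[C@](C)(C(=O)OC(C)(C)C)[C@@H]2[C@H](OC(=O)c2ccccc2)[C@H]1O3
F6 | step 11 | (E)-tert-butyl[(3-iodobut-2-en-1-yl)oxy]dimethylsilane | C/C(I)=C\CO[Si](C)(C)C(C)(C)C
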